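**Strategy.** The cycloheptane of the target bears the C10 methyl, the C8 oxygen and the C7 isopropyl group in the same mutual arrangement as the methyl, hydroxyl and isopropyl groups of thymol. Six of its carbons (C1, C10, C9, C8, C7, C6) are therefore drawn from thymol's arene. The seventh, C5, is inserted by an enantioselective intramolecular Buchner reaction of a diazoketone whose tether (C2–C4) hangs from C1, para to oxygen. That one operation closes the cyclopentane C1–C5, enlarges the benzene ring by one carbon, creates the C5 stereocentre and leaves C8 as a masked ketone. The precursor is 1-diazo-4-arylbutan-2-one 10, assembled from thymol, acrylic acid and trimethylsilyldiazomethane.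

Key step: step 7

Remark: guaiane numbering is used (C1/C5 ring fusion, C2–C4 complete the five-membered ring, C6–C10 the seven-membered ring, C14 on C10, C15 on C4); α is the face of H1, β the face of H5; the SMILES strings in the compound list are authoritative.
Assumption: the sense of induction of the bis(oxazoline) ligand on this arene is taken to be settled by a small scouting run, and the antipode that gives (8aS)-12 is used.

Step 1
Reactants: 1 thymol
Product: 2 4-bromo-2-isopropyl-5-methylphenol (4-bromothymol)
Conditions: NBS, MeCN, 0 °C to rt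
Reagents that add atoms: N-bromosuccinimide, O=C1CCC(=O)N1Br
Why: Electrophilic aromatic bromination in which the hydroxyl group directs to its free para position, the open ortho site being flanked by hydroxyl and methyl; no stereocentre is formed.

Step 2
Reactants: 2 4-bromothymol
Product: 3 (4-bromo-2-isopropyl-5-methylphenoxy)triisopropylsilane
Conditions: TIPSOTf, 2,6-lutidine, CH2Cl2, 0 °C to rt
Reagents that add atoms: triisopropylsilyl triflate, CC(C)[Si](OS(=O)(=O)C(F)(F)F)(C(C)C)C(C)C
Why: O-Silylation of the hindered phenol with the reactive silyl triflate gives a bulky aryl silyl ether that withstands the palladium, acid chloride and carbenoid chemistry ahead and later serves as an isolable silyl enol ether.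

Step 3
Reactants: 3 aryl bromide; 4 acrylic acid
Product: 5 (E)-3-[5-isopropyl-2-methyl-4-(triisopropylsilyloxy)phenyl]acrylic acid
Conditions: Pd(OAc)2 (cat.), P(o-tol)3, Et3N, DMF, 100 °C; dilute aqueous citric acid work-up
Reagents that add atoms: none
Why: Heck reaction (oxidative addition of the aryl bromide to zerovalent palladium, syn insertion of the acrylate, syn β-hydride elimination) gives the E-cinnamic acid, the bulky phosphine coping with the ortho methyl group.

Step 4
Reactants: 5 cinnamic acid
Product: 6 3-[5-isopropyl-2-methyl-4-(triisopropylsilyloxy)phenyl]propanoic acid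
Conditions: H2 (1 atm), 10% Pd/C, EtOAc, rt
Reagents that add atoms: none
Why: Heterogeneous catalytic hydrogenation saturates only the conjugated alkene; arene, acid and aryl silyl ether are inert and no stereocentre arises.

Step 5
Reactants: 6 propanoic acid
Product: 7 3-[5-isopropyl-2-methyl-4-(triisopropylsilyloxy)phenyl]propanoyl chloride
Conditions: (COCl)2, DMF (cat.), CH2Cl2, 0 °C to rt; volatiles removed
Reagents that add atoms: oxalyl chloride, O=C(Cl)C(=O)Cl
Why: Acid chloride formation through the chloroiminium (Vilsmeier-type) intermediate under mild conditions that the aryl silyl ether tolerates.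

Step 6
Reactants: 7 acid chloride; 8 trimethylsilyldiazomethane
Product: 10 1-diazo-4-[5-isopropyl-2-methyl-4-(triisopropylsilyloxy)phenyl]butan-2-one, via C-silyl diazoketone 9 (not isolated)
Conditions: 8 (hexane solution), Et3N, THF–MeCN 1:1, 0 °C; aqueous NaHCO3 work-up
Reagents that add atoms: none
Why: C-Acylation of the diazoalkane, as in the first stage of an Arndt–Eistert sequence, with Et3N taking up HCl, followed by protodesilylation of the labile C–Si bond on aqueous work-up.

Step 7
Reactants: 10 diazoketone
Product: 12 (8aS)-7-isopropyl-4-methyl-6-(triisopropylsilyloxy)-3,8a-dihydroazulen-1(2H)-one (C4 ketone; H5 β; C1=C10, C8=C9 and C6=C7), via norcaradiene 11 (not isolated)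
Conditions: [Cu(MeCN)4]PF6 (5 mol %), 2,2'-isopropylidenebis(4-phenyl-2-oxazoline) (6 mol %, antipode giving 8aS), NaB[3,5-(CF3)2C6H3]4 (6 mol %), CH2Cl2, 40 °C, slow addition of 10; filtration through neutral alumina, used without delay
Reagents that add atoms: none
Why: Loss of N2 gives an electrophilic carbenoid of monovalent copper at C5 that cyclopropanates the C1–C6 bond of the arene to norcaradiene 11, and thermal disrotatory six-electron electrocyclic opening of the C1–C6 σ bond then gives cycloheptatriene 12; this is the intramolecular Buchner reaction of 1-diazo-4-arylbutan-2-ones, known with copper bis(oxazoline) catalysts. The cyclopentanone closes by C5–C1 bond formation in a 5-exo sense (the attacked C1–C6 π bond lies outside the new ring), while the seven-membered ring is not closed but arises by one-carbon enlargement of the benzene ring when C1–C6 opens. C5 is the only stereocentre of 12 and is set by the C2-symmetric bis(oxazoline) on copper, which selects the arene face to which the carbenoid adds; the cis fusions in 11 are enforced by geometry and the ring opening does not touch C5. The step needs addition across C1–C6 and not C1–C10, which the C10 methyl group secures by blocking the substituted ortho position, and the para silyloxy group makes C1 nucleophilic and emerges as the C8 silyl enol ether. Product 12 is kept away from acid (rearrangement to a 2-tetralone) and from base (acidic C5–H).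

Step 8
Reactants: 12 azulenone; 13 methylmagnesium bromide
Product: 15 (5βH)-4β-methyl-8-(triisopropylsilyloxy)guaia-1(10),6,8-trien-4α-ol, via methylcerium dichloride 14 (not isolated)
Conditions: anhydrous CeCl3, 13, THF, −78 °C; pH 7 aqueous buffer quench
Reagents that add atoms: none
Why: 1,2-Addition of the weakly basic organocerium reagent avoids enolisation of the acidic C5–H, and the methyl group enters on the β face of the cyclopentanone, syn to H5 and anti to the C5–C6 bond that carries the folded triene, so C4 receives an α hydroxyl and a β methyl.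

Step 9
Reactants: 15 tertiary carbinol
Product: 16 4α-hydroxy-(5βH)-guaia-1(10),6-dien-8-one
Conditions: Bu4NF, AcOH (1:1), THF, −78 to −40 °C; crude product used at once
Reagents that add atoms: none
Why: Fluoride cleavage of the silyl enol ether releases an extended enolate that is protonated kinetically at its α carbon C9 by the acetic acid buffer, giving the C8 ketone with C6=C7 conjugated and C1=C10 still in place; no stereocentre is created.

Step 10
Reactants: 16 dienone
Product: 17 4α-hydroxy-(1αH,5βH,7αH,10αH)-guaian-8-one
Conditions: H2 (1 atm, raised if required), [Ir(cod)(PCy3)(py)]PF6 (5–10 mol %), CH2Cl2, 0 °C to rt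
Reagents that add atoms: none
Why: Hydroxyl-directed homogeneous hydrogenation: the cationic iridium binds the 4α-hydroxyl and delivers hydrogen to the α faces of the homoallylic C6=C7 and C1=C10 bonds, which fixes H7α (isopropyl β), H1α (trans to H5β) and, transiently, H10α.

Step 11
Reactants: 17 hydroxy ketone
Product: 18 (1αH,5βH,7αH,10αH)-guai-3-en-8-one
Conditions: Burgess reagent (MeO2CN–SO2NEt3 inner salt), toluene, 60 °C
Reagents that add atoms: none
Why: Burgess dehydration is a syn (Ei) elimination of the tertiary sulfamate, and because H5 lies anti to the 4α-oxygen the ring proton removed is H3α, so the trisubstituted C3=C4 alkene forms instead of the C4=C5 isomer.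

Step 12
Reactants: 18 ene-ketone
Product: 20 (1αH,5βH,7αH,10αH)-8-(trimethylsilyloxy)guaia-3,8-diene, via lithium enolate 19 (not isolated)
Conditions: LiN(i-Pr)2, THF, −78 °C; then Me3SiCl, −78 to 0 °C
Reagents that add atoms: chlorotrimethylsilane, C[Si](C)(C)Cl
Why: Kinetic deprotonation by the hindered lithium amide occurs at the C9 methylene and not at the isopropyl-bearing C7 methine, and O-silylation traps that regioisomer without touching C7.

Step 13
Reactants: 20 silyl enol ether
Product: 21 (1αH,5βH,7αH)-guaia-3,9-dien-8-one
Conditions: Pd(OAc)2 (1.1 equiv), MeCN, rt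
Reagents that add atoms: none
Why: Saegusa oxidation: transfer of the enolate to palladium at C9 and syn β-hydride elimination of H10 give the C9=C10 enone regiospecifically, leaving C1, C5 and C7 unchanged.

Step 14
Reactants: 21 dienone
Product: 22 9α,10α-epoxy-(1αH,5βH,7αH)-guai-3-en-8-one
Conditions: t-BuOOH (decane), DBU, CH2Cl2, 0 °C to rt, short reaction time
Reagents that add atoms: tert-butyl hydroperoxide, CC(C)(C)OO
Why: Weitz–Scheffer nucleophilic epoxidation affects only the enone (the C3=C4 alkene is not electrophilic); the peroxide anion should add to C10 anti to the allylic C1–C5 bond, that is on the α face beside pseudoaxial H1, and the enolate closes the oxirane on the same face, making the C10–O bond α.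

Step 15
Reactants: 22 epoxy ketone
Product: 23 10α-hydroxy-(1αH,5βH,7αH)-guai-3-en-8-one
Conditions: SmI2 (2.2 equiv), THF–MeOH, −90 °C
Reagents that add atoms: none
Why: Reductive opening of an α,β-epoxy ketone: SmI2 forms the ketyl, the adjacent C9–O bond is cleaved, and the samarium enolate is protonated at C9 by MeOH, while the C10–O bond is not involved, so the 10α-hydroxyl configuration is retained.

Step 16
Reactants: 23 β-hydroxy ketone
Product: 24 (1αH,5βH,7αH)-guai-3-ene-8β,10α-diol
Conditions: Me4NBH(OAc)3, MeCN–AcOH 1:1, −30 °C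
Reagents that add atoms: none
Why: Evans–Saksena reduction: the 10α-hydroxyl exchanges onto boron and delivers hydride intramolecularly to the α face of the C8 carbonyl, which is also the face away from the 7β-isopropyl group, giving the 8β-alcohol anti to the C10 hydroxyl.

Step 17
Reactants: 25 vanillic acid
Product: 26 tert-butyldimethylsilyl 4-(tert-butyldimethylsilyloxy)-3-methoxybenzoate
Conditions: TBSCl (2.2 equiv), imidazole, DMF, rt
Reagents that add atoms: tert-butyldimethylsilyl chloride, CC(C)(C)[Si](C)(C)Cl
Why: Silylation of both acidic hydroxyls masks the phenol and provides a silyl ester that is a direct acid chloride precursor.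

Step 18
Reactants: 26 bis-silyl vanillate
Product: 27 4-(tert-butyldimethylsilyloxy)-3-methoxybenzoyl chloride
Conditions: (COCl)2, DMF (cat.), CH2Cl2, 0 °C to rt; volatiles removed
Reagents that add atoms: oxalyl chloride, O=C(Cl)C(=O)Cl
Why: Silyl esters are converted by oxalyl chloride and catalytic DMF into acid chlorides under neutral conditions with release of the silyl chloride, so the aryl silyl ether is not exposed to HCl.

Step 19
Reactants: 24 diol; 27 acid chloride
Product: 28 10α-hydroxy-(1αH,5βH,7αH)-guai-3-en-8β-yl 4-(tert-butyldimethylsilyloxy)-3-methoxybenzoate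
Conditions: Et3N, DMAP, CH2Cl2, 0 to 40 °C
Reagents that add atoms: none
Why: DMAP-catalysed acylation (acylpyridinium transfer) of the secondary 8β-hydroxyl; the tertiary 10α-hydroxyl is too hindered to react and no stereocentre is touched.

Step 20
Reactants: 28 ester
Product: 29 3α,4α-epoxy-10α-hydroxy-(1αH,5βH,7αH)-guaian-8β-yl 4-(tert-butyldimethylsilyloxy)-3-methoxybenzoate
Conditions: mCPBA, CH2Cl2–aqueous NaHCO3, 0 °C
Reagents that add atoms: 3-chloroperoxybenzoic acid, O=C(OO)c1cccc(Cl)c1
Why: Prilezhaev epoxidation of the only alkene; the peracid should add to the α face, anti to pseudoaxial H5 on allylic C5 (the staggered approach, C1 being puckered to the α side) and away from the β-disposed C10 methyl, isopropyl and ester groups, giving the 3α,4α-epoxide, whereas delivery by a metal bound to the 10α-hydroxyl is not relied on because that oxygen lies near the cyclopentene plane and far from C3.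

Step 21
Reactants: 29 silyl-protected epoxide
Product: 30 3α,4α-epoxy-10α-hydroxy-(1αH,5βH,7αH)-guaian-8β-yl 4-hydroxy-3-methoxybenzoate (CNP0136245.2)
Conditions: Bu4NF, AcOH (1:1), THF, 0 °C
Reagents that add atoms: none
Why: Fluoride cleavage of the aryl silyl ether, buffered with acetic acid so that the liberated phenoxide is protonated at once and neither the ester nor the epoxide is attacked.

**Compound list**

1 | thymol | Cc1ccc(C(C)C)c(O)c1 | starting material
2 | 4-bromo-2-isopropyl-5-methylphenol | Cc1cc(O)c(C(C)C)cc1Br | intermediate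
3 | (4-bromo-2-isopropyl-5-methylphenoxy)triisopropylsilane | Cc1cc(O[Si](C(C)C)(C(C)C)C(C)C)c(C(C)C)cc1Br | intermediate
4 | acrylic acid | C=CC(=O)O | starting material
5 | (E)-3-[5-isopropyl-2-methyl-4-(triisopropylsilyloxy)phenyl]acrylic acid | CC(C)c1cc(/C=C/C(=O)O)c(C)cc1O[Si](C(C)C)(C(C)C)C(C)C | intermediate
6 | 3-[5-isopropyl-2-methyl-4-(triisopropylsilyloxy)phenyl]propanoic acid | CC(C)c1cc(CCC(=O)O)c(C)cc1O[Si](C(C)C)(C(C)C)C(C)C | intermediate
7 | 3-[5-isopropyl-2-methyl-4-(triisopropylsilyloxy)phenyl]propanoyl chloride | CC(C)c1cc(CCC(=O)Cl)c(C)cc1O[Si](C(C)C)(C(C)C)C(C)C | intermediate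
8 | trimethylsilyldiazomethane | C[Si](C)(C)C=[N+]=[N-] | starting material
9 | 1-diazo-1-(trimethylsilyl)-4-arylbutan-2-one (C-silyl diazoketone, not isolated) | CC(C)c1cc(CCC(=O)C(=[N+]=[N-])[Si](C)(C)C)c(C)cc1O[Si](C(C)C)(C(C)C)C(C)C | intermediate
10 | 1-diazo-4-[5-isopropyl-2-methyl-4-(triisopropylsilyloxy)phenyl]butan-2-one | CC(C)c1cc(CCC(=O)C=[N+]=[N-])c(C)cc1O[Si](C(C)C)(C(C)C)C(C)C | intermediate
11 | norcaradiene valence tautomer (cyclopropane C1–C5–C6, not isolated) | O=C1CC[C@]23C(C)=CC(O[Si](C(C)C)(C(C)C)C(C)C)=C(C(C)C)[C@H]2[C@H]13 | intermediate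
12 | (8aS)-7-isopropyl-4-methyl-6-(triisopropylsilyloxy)-3,8a-dihydroazulen-1(2H)-one | O=C1CCC2=C(C)C=C(O[Si](C(C)C)(C(C)C)C(C)C)C(C(C)C)=C[C@H]12 | intermediate
13 | methylmagnesium bromide | C[Mg]Br | starting material
14 | methylcerium dichloride (not isolated) | C[Ce](Cl)Cl | intermediate
15 | (5βH)-4β-methyl-8-(triisopropylsilyloxy)guaia-1(10),6,8-trien-4α-ol | C[C@@]1(O)CCC2=C(C)C=C(O[Si](C(C)C)(C(C)C)C(C)C)C(C(C)C)=C[C@H]12 | intermediate
16 | 4α-hydroxy-(5βH)-guaia-1(10),6-dien-8-one | C[C@@]1(O)CCC2=C(C)CC(=O)C(C(C)C)=C[C@H]12 | intermediate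
17 | 4α-hydroxy-(1αH,5βH,7αH,10αH)-guaian-8-one | O=C1C[C@H](C)[C@@H]2CC[C@@](C)(O)[C@H]2C[C@@H]1C(C)C | intermediate
18 | (1αH,5βH,7αH,10αH)-guai-3-en-8-one | O=C1C[C@H](C)[C@@H]2CC=C(C)[C@H]2C[C@@H]1C(C)C | intermediate
19 | lithium C8–C9 enolate of 18 (not isolated) | [Li]OC1=C[C@H](C)[C@@H]2CC=C(C)[C@H]2C[C@@H]1C(C)C | intermediate
20 | (1αH,5βH,7αH,10αH)-8-(trimethylsilyloxy)guaia-3,8-diene | C[Si](C)(C)OC1=C[C@H](C)[C@@H]2CC=C(C)[C@H]2C[C@@H]1C(C)C | intermediate
21 | (1αH,5βH,7αH)-guaia-3,9-dien-8-one | O=C1C=C(C)[C@@H]2CC=C(C)[C@H]2C[C@@H]1C(C)C | intermediate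
22 | 9α,10α-epoxy-(1αH,5βH,7αH)-guai-3-en-8-one | O=C1[C@H]2O[C@@]2(C)[C@@H]3CC=C(C)[C@H]3C[C@@H]1C(C)C | intermediate
23 | 10α-hydroxy-(1αH,5βH,7αH)-guai-3-en-8-one | O=C1C[C@@](C)(O)[C@@H]2CC=C(C)[C@H]2C[C@@H]1C(C)C | intermediate
24 | (1αH,5βH,7αH)-guai-3-ene-8β,10α-diol | O[C@@H]1C[C@@](C)(O)[C@@H]2CC=C(C)[C@H]2C[C@@H]1C(C)C | intermediate
25 | vanillic acid | COc1cc(C(=O)O)ccc1O | starting material
26 | tert-butyldimethylsilyl 4-(tert-butyldimethylsilyloxy)-3-methoxybenzoate | COc1cc(C(=O)O[Si](C)(C)C(C)(C)C)ccc1O[Si](C)(C)C(C)(C)C | intermediate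
27 | 4-(tert-butyldimethylsilyloxy)-3-methoxybenzoyl chloride | COc1cc(C(=O)Cl)ccc1O[Si](C)(C)C(C)(C)C | intermediate
28 | 10α-hydroxy-(1αH,5βH,7αH)-guai-3-en-8β-yl 4-(tert-butyldimethylsilyloxy)-3-methoxybenzoate | COc1cc(C(=O)O[C@@H]2C[C@@](C)(O)[C@@H]3CC=C(C)[C@H]3C[C@@H]2C(C)C)ccc1O[Si](C)(C)C(C)(C)C | intermediate
29 | 3α,4α-epoxy-10α-hydroxy-(1αH,5βH,7αH)-guaian-8β-yl 4-(tert-butyldimethylsilyloxy)-3-methoxybenzoate | COc1cc(C(=O)O[C@@H]2C[C@@](C)(O)[C@@H]3C[C@H]4O[C@@]4(C)[C@H]3C[C@@H]2C(C)C)ccc1O[Si](C)(C)C(C)(C)C | intermediate
30 | 3α,4α-epoxy-10α-hydroxy-(1αH,5βH,7αH)-guaian-8β-yl 4-hydroxy-3-methoxybenzoate (CNP0136245.2) | COc1cc(C(=O)O[C@@H]2C[C@@](C)(O)[C@@H]3C[C@H]4O[C@@]4(C)[C@H]3C[C@@H]2C(C)C)ccc1O | target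

**Step count.** 21 steps in total. The longest linear sequence is 19 steps from thymol (steps 1–16 and 19–21); steps 17–18 form the vanilloyl branch.

**Steps most likely to fail**

1. Step 7. The risk is insufficient discrimination between the two arene faces by the copper bis(oxazoline) carbenoid on this tetrasubstituted ring, so that C5 is formed with incomplete enantiomeric purity. The fallback replaces asymmetric catalysis by classical resolution. It sets out from diol 24 of incomplete enantiomeric purity (the material having been carried unchanged through steps 8–16) and returns to 24 as a single enantiomer. The C8 hydroxyl would be esterified with (S)-O-methylmandelic acid (EDC, catalytic DMAP, CH2Cl2, 0 °C). This should give the (S)-O-methylmandelate of 24 F1 together with the diastereomeric (S)-O-methylmandelate of ent-24 F2. The two would be separated by chromatography or crystallisation, and F1 cleaved with K2CO3 in MeOH to return 24.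

2. Step 10. The risk is incomplete or undirected delivery of hydrogen to the tetrasubstituted C1=C10 bond, or its migration into conjugation before it is reduced, so that the trans ring fusion is not secured. The fallback sets out from dienone 16 and rejoins the route at dienone 21. The hydrogenation with [Ir(cod)(PCy3)(py)]PF6 would be stopped once the trisubstituted C6=C7 bond has taken up hydrogen under hydroxyl direction, giving the 1(10)-ene ketone F3. The remaining alkene would then be reduced by hydrogen-atom-transfer hydrogenation (Mn(dpm)3 cat., PhSiH3, t-BuOOH, i-PrOH, rt), a radical process known to favour the thermodynamically preferred ring fusion, here trans. This should give 17 and/or the C10-epimeric ketone F4. Because C10 becomes trigonal again later, F4 would be taken through the conditions of steps 11–13: Burgess dehydration to the C10-epimeric ene-ketone F5, kinetic enolisation to the C10-epimeric lithium enolate F6, silylation to the C10-epimeric silyl enol ether F7, and oxidation with Pd(OAc)2, which converges on 21.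

3. Step 20. The risk is poor or reversed facial selectivity of the peracid on a cyclopentene whose two faces are sterically similar. The fallback sets out from ester 28 and returns at epoxide 29, using a β-face preference of electrophiles in the opposite sense. NBS in aqueous THF at 0 °C would form the β-bromonium ion, which water opens at the tertiary C4 from the α face to give the 3β-bromo-4α-hydroxy bromohydrin F8. DBU in CH2Cl2 would then close the 3α,4α-epoxide by backside displacement of bromide, giving 29.

**Further compounds**

F1 | step 7 | (S)-O-methylmandelate of 24 at the C8 hydroxyl | CO[C@H](C(=O)O[C@@H]1C[C@@](C)(O)[C@@H]2CC=C(C)[C@H]2C[C@@H]1C(C)C)c1ccccc1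
F2 | step 7 | (S)-O-methylmandelate of ent-24 (diastereomer removed) | CO[C@H](C(=O)O[C@H]1C[C@](C)(O)[C@H]2CC=C(C)[C@@H]2C[C@H]1C(C)C)c1ccccc1
F3 | step 10 | 4α-hydroxy-(5βH,7αH)-guai-1(10)-en-8-one | O=C1CC(C)=C2CC[C@@](C)(O)[C@H]2C[C@@H]1C(C)C
F4 | step 10 | 4α-hydroxy-(1αH,5βH,7αH,10βH)-guaian-8-one (C10 epimer of 17) | O=C1C[C@@H](C)[C@@H]2CC[C@@](C)(O)[C@H]2C[C@@H]1C(C)C
F5 | step 10 | (1αH,5βH,7αH,10βH)-guai-3-en-8-one (C10 epimer of 18) | O=C1C[C@@H](C)[C@@H]2CC=C(C)[C@H]2C[C@@H]1C(C)C
F6 | step 10 | lithium C8–C9 enolate of F5 (C10 epimer of 19) | [Li]OC1=C[C@@H](C)[C@@H]2CC=C(C)[C@H]2C[C@@H]1C(C)C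
F7 | step 10 | (1αH,5βH,7αH,10βH)-8-(trimethylsilyloxy)guaia-3,8-diene (C10 epimer of 20) | C[Si](C)(C)OC1=C[C@@H](C)[C@@H]2CC=C(C)[C@H]2C[C@@H]1C(C)C
F8 | step 20 | 3β-bromo-4α,10α-dihydroxy-(1αH,5βH,7αH)-guaian-8β-yl 4-(tert-butyldimethylsilyloxy)-3-methoxybenzoate | COc1cc(C(=O)O[C@@H]2C[C@@](C)(O)[C@@H]3C[C@H](Br)[C@@](C)(O)[C@H]3C[C@@H]2C(C)C)ccc1O[Si](C)(C)C(C)(C)C
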